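**Plan**

- Hardest feature: the isolated equatorial C2–Cl on ring A, which has no neighbouring functional group, on a trans-decalin that also carries 7β-OAc, the C8 exo-methylene and the 9β side chain with the remote C12/C13 pair.
- Retrosynthetic cuts: C12–C13 (auxiliary aldol, imide ring closed last), C11–C12 and C9–C11 (one-carbon units), then ring A at C3–C4 together with C2–Cl, then C10–C1 and C10–CH3. What remains is ring B, which is (R)-carvone.
- Enabling feature: ring B is a p-menthane. The C17 methyl on C8 is para to C5, whose isopropenyl carbon is C4; the carvone carbonyl is C9 and its α′ carbon is C10. C2 lies on an unsubstituted C1H2–C2HCl–C3H2 strip, 1,3 to the gem-dimethyl carbon C4. A C4 cation adding to the terminal carbon (C3) of a C10 allyl group therefore closes ring A and leaves the charge on C2 for chloride.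
- Forward order: carvone, C10 methylation and allylation, chloride-terminated cation–olefin cyclization (ring A and C2–Cl), C9 methylenation, hydroboration–carbonylation (C9–H, C11, C12), Δ7 to 7β-OAc/8(17)-ene, aldol, imide closure.
- Stereochemistry: C5 from (R)-carvone; C10 by alkylation anti to isopropenyl; C2 by chair anti-addition (equatorial Cl); C9 by α-face hydroboration; C7 by axial hydride delivery; C12/C13 by the (R)-benzyloxazolidinone syn-aldol.

Key step: step 3

Remark: labdane numbering (C1–C20) is used for all intermediates. The target SMILES corresponds to 2α-Cl, 5α-H, 7β-OAc, 9α-H, 10β-Me and (12S,13R), a syn-aldol relationship. TiCl4 in step 3 is treated as a Lewis acid promoter that is not consumed.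

**Route**

Step 1
Reactants: 1 (R)-(−)-carvone
Product: 3 (5R)-6-methylcarvone (C6 epimers), via lithium dienolate 2 (not isolated)
Conditions: LDA, THF, −78 °C; MeI, −78 → 0 °C
Reagents that add atoms: iodomethane, CI
Why: Kinetic α′-deprotonation of the cross-conjugated enone and SN2 methylation (enolate alkylation); the C6 configuration is irrelevant because this carbon is re-enolized in step 2.

Step 2
Reactants: 3 (5R)-6-methylcarvone
Product: 5 (5S,6S)-6-allyl-6-methylcarvone (allyl trans to isopropenyl), via lithium enolate 4 (not isolated)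
Conditions: LDA, THF/DMPU, −78 °C; allyl bromide, −78 → 0 °C
Reagents that add atoms: allyl bromide, C=CCBr
Why: Enolate alkylation of the tetrasubstituted α′-enolate on the face opposite the C5 isopropenyl group, the established sense for 6-alkylcarvone enolates, sets quaternary C10 with methyl cis and allyl trans to isopropenyl.

Step 3
Reactants: 5 (5S,6S)-6-allyl-6-methylcarvone
Product: 7 (4aS,7S,8aS)-7-chloro-2,5,5,8a-tetramethyl-4a,5,6,7,8,8a-hexahydronaphthalen-1(4H)-one (2α-chloro-Δ7-9-ketone in labdane numbering), via tertiary chloride 6 (not isolated)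
Conditions: HCl (g), CH2Cl2, −78 → 0 °C; then TiCl4 (2.2 equiv), CH2Cl2, −78 → −30 °C
Reagents that add atoms: hydrogen chloride, Cl
Why: Proposed new method: Markovnikov addition of HCl to the isopropenyl group gives tertiary chloride 6; TiCl4 ionizes it to the C4 2-propyl cation, which adds to the terminal carbon C3 of the C10 allyl group while chloride (as TiCl5−) is delivered to C2, so the net change is addition of C4–Cl across the C2=C3 bond. The closest known reaction types are the Lewis-acid-promoted addition of tert-alkyl chlorides to 1-alkenes (which gives secondary chlorides because the product ionizes far more slowly than the reactant), the Lansbury chloro-olefin annulation and Prins cyclizations with chloride capture. Ring A closes 6-endo-trig through a chair in which the C5–C4 and C10–C1 bonds are trans-diequatorial on ring B, giving the trans-decalin; the 5-exo alternative would need a primary cation. The new C2 stereocenter follows from anti addition across C2=C3 in that chair, which places chloride anti to the new C3–C4 ring bond and hence equatorial (2α), and the axial β face is in addition blocked by the syn-axial C4 and C10 methyl groups. The step needs ionization of the tertiary but not the secondary chloride, and no participation of the other π system; the substrate secures this because the enone alkene is electron-poor, its carbonyl is tied up by TiCl4, and C10 is quaternary so no enolization or aromatization is possible.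

Step 4
Reactants: 7 chloro enone
Product: 8 2α-chloro-9(11),7-diene (C9 exocyclic methylene, Δ7)
Conditions: Ph3PCH3Br, KOtBu, toluene, 80 °C
Reagents that add atoms: methyltriphenylphosphonium bromide, C[P+](c1ccccc1)(c1ccccc1)c1ccccc1.[Br-]
Why: Wittig methylenation of the hindered conjugated ketone under forcing conditions; the equatorial C2 chloride on the rigid trans-decalin cannot reach an anti-periplanar E2 geometry and should survive the base.

Step 5
Reactants: 8 diene
Product: 11 2α-chloro-Δ7-C12 aldehyde (9β-CH2CHO, 9α-H), via B-alkyl-9-BBN 9 (not isolated), via boryl alkoxyaluminate 10 (not isolated)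
Conditions: 9-BBN, THF, 0 → 60 °C; then CO (1 atm), LiAlH(OtBu)3, THF, −30 → 0 °C; then H2O2, pH 7 phosphate buffer, 0 °C
Reagents that add atoms: carbon monoxide, [C-]#[O+]
Why: 9-BBN hydroborates the 1,1-disubstituted exocyclic alkene in preference to the trisubstituted Δ7 alkene and from the α face opposite the axial C10 methyl (B on C11, H on C9α, equatorial 9β chain), and the hydride-assisted carbonylation of B-alkyl-9-BBN compounds (Brown carbonylation) followed by buffered peroxide gives the one-carbon-homologated aldehyde.

Step 6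
Reactants: 11 aldehyde
Product: 12 C12 dimethyl acetal
Conditions: HC(OMe)3, PPTS (cat.), MeOH, rt
Reagents that add atoms: trimethyl orthoformate, COC(OC)OC
Why: Acid-catalyzed acetalization masks the aldehyde against the peracid, aluminium amide, oxidant and hydride of steps 7–10.

Step 7
Reactants: 12 acetal
Product: 13 7α,8α-epoxide
Conditions: mCPBA, NaHCO3, CH2Cl2, 0 °C
Reagents that add atoms: meta-chloroperoxybenzoic acid, OOC(=O)c1cccc(Cl)c1
Why: Prilezhaev epoxidation of the only alkene, expected from the α face opposite the C10 methyl; the facial outcome is not critical because C7 becomes sp2 in step 9.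

Step 8
Reactants: 13 epoxide
Product: 14 7α-hydroxy-8(17)-ene acetal
Conditions: Et2Al–TMP (from LiTMP and Et2AlCl), toluene, 0 °C
Reagents that add atoms: none
Why: Aluminium-amide isomerization of a trisubstituted epoxide to the allylic alcohol (Yamamoto conditions) by syn removal of a proton from the C17 methyl group, the least hindered position, gives the exocyclic methylene and the secondary C7 alcohol.

Step 9
Reactants: 14 allylic alcohol
Product: 15 7-oxo-8(17)-ene acetal
Conditions: Dess–Martin periodinane, NaHCO3, CH2Cl2, 0 °C → rt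
Reagents that add atoms: none
Why: Dess–Martin oxidation of the secondary allylic alcohol under buffered, non-acidic conditions leaves the acetal and the exo-methylene enone intact.

Step 10
Reactants: 15 enone
Product: 16 7β-hydroxy-8(17)-ene acetal
Conditions: NaBH4, CeCl3·7H2O, MeOH, −78 °C
Reagents that add atoms: none
Why: Luche 1,2-reduction with axial hydride delivery from the α face gives the equatorial 7β-alcohol, the known outcome for 7-oxo-8(17)-ene decalins.

Step 11
Reactants: 16 7β-alcohol
Product: 17 7β-acetate acetal
Conditions: Ac2O, pyridine, DMAP (cat.), CH2Cl2, rt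
Reagents that add atoms: acetic anhydride, CC(=O)OC(C)=O
Why: Standard acylation of the only hydroxyl group, done before C12–OH exists so that the two secondary alcohols never need to be differentiated.

Step 12
Reactants: 17 acetate acetal
Product: 18 7β-acetoxy C12 aldehyde
Conditions: TsOH·H2O (cat.), acetone/H2O, rt
Reagents that add atoms: water, O
Why: Mild acid-catalyzed acetal hydrolysis (transacetalization to acetone) releases the aldehyde without cleaving the acetate or ionizing the allylic ester.

Step 13
Reactants: 19 (R)-4-benzyl-2-oxazolidinone, 20 3-cyanopropanoic acid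
Product: 22 (R)-4-benzyl-3-(3-cyanopropanoyl)oxazolidin-2-one, via mixed pivalic anhydride 21 (not isolated)
Conditions: PivCl, Et3N, THF, −20 °C; then 19, LiCl (cat.), −20 °C → rt
Reagents that add atoms: none
Why: N-acylation of the oxazolidinone through the mixed pivalic anhydride under LiCl/Et3N conditions, a standard preparation of Evans imides.

Step 14
Reactants: 18 aldehyde, 22 cyanopropanoyl imide
Product: 24 (12S,13R) syn-aldol adduct, via Z-boron enolate 23 (not isolated)
Conditions: 22, Bu2BOTf, iPr2NEt, CH2Cl2, −78 → 0 °C; then 18, −78 → 0 °C; pH 7 buffer, MeOH, H2O2, 0 °C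
Reagents that add atoms: none
Why: Evans syn-aldol through the Z-dibutylboron enolate and a Zimmerman–Traxler chair joins the two fragments at C12–C13 and sets both centers; the (R)-benzyl auxiliary (antipode of the one that gives 2S,3R adducts from alkyl aldehydes) delivers 12S,13R under reagent control.

Step 15
Reactants: 24 aldol adduct
Product: 26 haterumaimide N, via primary amide 25 (not isolated)
Conditions: [PtH(PMe2OH)(PMe2O)2H] (5 mol %), EtOH/H2O 4:1, 80 °C; then DBU (0.1 equiv), CH2Cl2, 0 °C
Reagents that add atoms: water, O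
Why: Neutral platinum-catalyzed nitrile hydration (Ghaffar–Parkins catalyst) gives the primary amide, whose nitrogen acylates the activated N-acyloxazolidinone carbonyl (5-exo-trig, aspartimide-type closure) to form the succinimide and release the auxiliary without base strong enough to cleave the acetate.

**Compound list**

1 | (R)-(−)-carvone | CC1=CC[C@H](CC1=O)C(C)=C | starting material
2 | lithium dienolate of carvone | CC1=CC[C@@H](C(C)=C)C=C1O[Li] | intermediate (not isolated)
3 | (5R)-2,6-dimethyl-5-(prop-1-en-2-yl)cyclohex-2-en-1-one (6-methylcarvone, C6 epimers) | CC1=CC[C@@H](C(C)=C)C(C)C1=O | intermediate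
4 | lithium enolate of 6-methylcarvone | CC1=CC[C@@H](C(C)=C)C(C)=C1O[Li] | intermediate (not isolated)
5 | (5S,6S)-6-allyl-2,6-dimethyl-5-(prop-1-en-2-yl)cyclohex-2-en-1-one | C=CC[C@]1(C)C(=O)C(C)=CC[C@H]1C(C)=C | intermediate
6 | 6-allyl-5-(2-chloropropan-2-yl)-2,6-dimethylcyclohex-2-en-1-one (tertiary chloride) | C=CC[C@]1(C)C(=O)C(C)=CC[C@H]1C(C)(C)Cl | intermediate (not isolated)
7 | (4aS,7S,8aS)-7-chloro-2,5,5,8a-tetramethyl-4a,5,6,7,8,8a-hexahydronaphthalen-1(4H)-one | CC1=CC[C@H]2C(C)(C)C[C@H](Cl)C[C@]2(C)C1=O | intermediate
8 | 2α-chloro-9-methylene-Δ7-decalin (diene) | CC1=CC[C@H]2C(C)(C)C[C@H](Cl)C[C@]2(C)C1=C | intermediate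
9 | B-(C11-alkyl)-9-borabicyclo[3.3.1]nonane (9α-H) | CC1=CC[C@H]2C(C)(C)C[C@H](Cl)C[C@]2(C)[C@H]1CB1C2CCCC1CCC2 | intermediate (not isolated)
10 | lithium α-(9-BBN) alkoxy-tri-tert-butoxyaluminate | [Li+].CC1=CC[C@H]2C(C)(C)C[C@H](Cl)C[C@]2(C)[C@H]1CC(O[Al-](OC(C)(C)C)(OC(C)(C)C)OC(C)(C)C)B1C2CCCC1CCC2 | intermediate (not isolated)
11 | 2α-chloro-Δ7-9β-(2-oxoethyl) decalin (C12 aldehyde) | CC1=CC[C@H]2C(C)(C)C[C@H](Cl)C[C@]2(C)[C@H]1CC=O | intermediate
12 | C12 dimethyl acetal of 11 | CC1=CC[C@H]2C(C)(C)C[C@H](Cl)C[C@]2(C)[C@H]1CC(OC)OC | intermediate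
13 | 7α,8α-epoxide of 12 | C[C@@]12O[C@@H]1C[C@H]1C(C)(C)C[C@H](Cl)C[C@]1(C)[C@H]2CC(OC)OC | intermediate
14 | 2α-chloro-7α-hydroxy-8(17)-ene C12 dimethyl acetal | C=C1[C@H](O)C[C@H]2C(C)(C)C[C@H](Cl)C[C@]2(C)[C@H]1CC(OC)OC | intermediate
15 | 2α-chloro-7-oxo-8(17)-ene C12 dimethyl acetal | C=C1C(=O)C[C@H]2C(C)(C)C[C@H](Cl)C[C@]2(C)[C@H]1CC(OC)OC | intermediate
16 | 2α-chloro-7β-hydroxy-8(17)-ene C12 dimethyl acetal | C=C1[C@@H](O)C[C@H]2C(C)(C)C[C@H](Cl)C[C@]2(C)[C@H]1CC(OC)OC | intermediate
17 | 7β-acetoxy-2α-chloro-8(17)-ene C12 dimethyl acetal | C=C1[C@@H](OC(C)=O)C[C@H]2C(C)(C)C[C@H](Cl)C[C@]2(C)[C@H]1CC(OC)OC | intermediate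
18 | 7β-acetoxy-2α-chloro-8(17)-ene C12 aldehyde | C=C1[C@@H](OC(C)=O)C[C@H]2C(C)(C)C[C@H](Cl)C[C@]2(C)[C@H]1CC=O | intermediate
19 | (R)-4-benzyl-2-oxazolidinone | O=C1N[C@H](Cc2ccccc2)CO1 | starting material
20 | 3-cyanopropanoic acid | N#CCCC(=O)O | starting material
21 | 3-cyanopropanoic pivalic anhydride | CC(C)(C)C(=O)OC(=O)CCC#N | intermediate (not isolated)
22 | (R)-4-benzyl-3-(3-cyanopropanoyl)oxazolidin-2-one | N#CCCC(=O)N1[C@H](Cc2ccccc2)COC1=O | intermediate
23 | Z-dibutylboron enolate of 22 | CCCCB(CCCC)O/C(=C\CC#N)N1[C@H](Cc2ccccc2)COC1=O | intermediate (not isolated)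
24 | (12S,13R) syn-aldol adduct (N-acyloxazolidinone, C14 nitrile) | C=C1[C@@H](OC(C)=O)C[C@H]2C(C)(C)C[C@H](Cl)C[C@]2(C)[C@H]1C[C@H](O)[C@@H](CC#N)C(=O)N1[C@H](Cc2ccccc2)COC1=O | intermediate
25 | primary amide from hydration of 24 | C=C1[C@@H](OC(C)=O)C[C@H]2C(C)(C)C[C@H](Cl)C[C@]2(C)[C@H]1C[C@H](O)[C@@H](CC(N)=O)C(=O)N1[C@H](Cc2ccccc2)COC1=O | intermediate (not isolated)
26 | haterumaimide N | C=C1[C@@H](OC(C)=O)C[C@H]2C(C)(C)C[C@H](Cl)C[C@]2(C)[C@H]1C[C@H](O)[C@H]1CC(=O)NC1=O | target

**Count and risks**

Total steps: 15. Longest linear sequence: 14 (steps 1–12, 14, 15); step 13 is a one-step side branch.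

Steps most likely to fail:

1. Step 3 (Proposed new method). What may go wrong: the secondary C2 cation may undergo hydride or Wagner–Meerwein shifts before chloride capture. A 1,2-hydride shift from C5 to the C4 cation, followed by elimination to the isopropylidene isomer, could also scramble the ring fusion, or the reaction could stall at the tertiary chloride. Fallback with known chemistry, setting out from 3 and returning at 7: the lithium enolate of 3 is alkylated with 2,3-dichloropropene (same facial sense) to give 6-(2-chloroallyl)-6-methylcarvone F1. Lansbury chloro-olefin annulation (HCO2H, then aqueous work-up), in which the chloro-stabilized cation is hydrolyzed, closes ring A to the 2,9-dione F2. NaBH4 at low temperature reduces the unhindered saturated C2 ketone from the equatorial side, the axial face being blocked by the C4 and C10 methyls, to the axial 2β-alcohol F3. Appel chlorination (PPh3, CCl4) with inversion then gives 7.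

2. Step 5. What may go wrong: CO uptake by the hindered, β-branched B-alkyl-9-BBN may be slow, or the carbonylation intermediate may be over-reduced to the homologated alcohol. Fallback, setting out from 8 and returning at 12: hydroboration–oxidation (9-BBN; NaOH, H2O2) gives the C11 primary alcohol F4. Dess–Martin oxidation gives the β,γ-unsaturated C11 aldehyde F5. Wittig reaction with Ph3P=CHOMe gives the enol ether F6, and MeOH with PPTS converts it directly into acetal 12.

3. Step 15. What may go wrong: nitrile hydration may be incomplete, or retro-aldol cleavage and lactonization through C12–OH may compete with N-acylation during ring closure. Fallback, setting out from 18 and returning at 26: thiazolium-catalyzed Stetter addition of aldehyde 18 to N-(4-methoxybenzyl)maleimide gives the 3-acylsuccinimide F7, whose C13 is configurationally labile. Dynamic kinetic asymmetric transfer hydrogenation (Noyori–Ikariya Ru–TsDPEN catalyst, the antipode chosen for the 12S carbinol, HCO2H/Et3N) gives the syn (12S,13R) hydroxy imide F8. Ceric ammonium nitrate then removes the N-PMB group to give 26.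

**Further compounds**

F1 | step 3 | (5S,6S)-6-(2-chloroallyl)-2,6-dimethyl-5-(prop-1-en-2-yl)cyclohex-2-en-1-one | C=C(Cl)C[C@]1(C)C(=O)C(C)=CC[C@H]1C(C)=C
F2 | step 3 | 4,4,8,10-tetramethyl-Δ7-decalin-2,9-dione (labdane numbering) | CC1=CC[C@H]2C(C)(C)CC(=O)C[C@]2(C)C1=O
F3 | step 3 | 2β-hydroxy-Δ7-9-ketone | CC1=CC[C@H]2C(C)(C)C[C@@H](O)C[C@]2(C)C1=O
F4 | step 5 | 2α-chloro-Δ7-C11 primary alcohol | CC1=CC[C@H]2C(C)(C)C[C@H](Cl)C[C@]2(C)[C@H]1CO
F5 | step 5 | 2α-chloro-Δ7-C11 aldehyde | CC1=CC[C@H]2C(C)(C)C[C@H](Cl)C[C@]2(C)[C@H]1C=O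
F6 | step 5 | C11=C12 methyl enol ether (E/Z) | CC1=CC[C@H]2C(C)(C)C[C@H](Cl)C[C@]2(C)[C@H]1C=COC
F7 | step 15 | 12-oxo N-PMB succinimide (C13 epimers) | C=C1[C@@H](OC(C)=O)C[C@H]2C(C)(C)C[C@H](Cl)C[C@]2(C)[C@H]1CC(=O)C1CC(=O)N(Cc2ccc(OC)cc2)C1=O
F8 | step 15 | (12S,13R) N-PMB haterumaimide N | C=C1[C@@H](OC(C)=O)C[C@H]2C(C)(C)C[C@H](Cl)C[C@]2(C)[C@H]1C[C@H](O)[C@H]1CC(=O)N(Cc2ccc(OC)cc2)C1=O
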